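The benzene ring is read as a folded polyketide. Carboxyl carbon C7, ring carbons C1–C6 and the benzylic CH2 form a 3,5,7-trioxo acid chain. The bond joining C1 (which carries the carboxyl) to C6 (which carries the side chain) is retrosynthetically an aldol bond. Closing it on a dioxinone-masked diketone builds the arene in one operation and sets the 2,4-dioxygenation. It leaves C7 and the C2 oxygen tied as an acetonide, so only the C4 phenol is open to methylation. The precursor is a 2,2-dimethyl-1,3-dioxin-4-one bearing at its 6-position a 2,4-dioxoheptadecyl chain with an (R)-silyloxy group. The stereocentre comes from (R)-3-hydroxytetradecanoic acid. A late direct silyl-to-acetyl exchange avoids a lactonization-prone hydroxy ester.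

Key step: step 5

Assumption and numbering: arene C1 bears carboxyl C7, C2 the OH, C4 the OMe and C6 the side chain; primed numbers count along the side chain of 9 starting at the dioxinone; β-dicarbonyl compounds are drawn as keto forms although they should be largely enolized; LDA is the commercial solution. Atom map: 4 supplies C7, C1, C2 and C3; 5 supplies C4 and C5; the carboxyl carbon of 1 becomes C6.

Step 1
Reactants: 1 (R)-3-hydroxytetradecanoic acid
Product: 2 (3R)-3-hydroxy-N-methoxy-N-methyltetradecanamide
Conditions: MeNHOMe·HCl, EDC·HCl, HOBt, iPr2NEt, CH2Cl2, 0 °C → rt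
Reagents that add atoms: N,O-dimethylhydroxylamine hydrochloride, CNOC.Cl
Why: Carbodiimide-mediated amide coupling, in which the activated carboxyl should be captured by the amine much faster than by the secondary hydroxyl and the β-stereocentre takes no part, so the hydroxy acid needs no prior protection.

Step 2
Reactants: 2 (3R)-3-hydroxy-N-methoxy-N-methyltetradecanamide
Product: 3 (3R)-3-(tert-butyldimethylsilyloxy)-N-methoxy-N-methyltetradecanamide
Conditions: TBSCl, imidazole, DMF, rt
Reagents that add atoms: tert-butyldimethylsilyl chloride, CC(C)(C)[Si](C)(C)Cl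
Why: Imidazole-promoted silylation of a secondary alcohol replaces only the O–H hydrogen and so keeps the R configuration, and this silyl ether is chosen because silanolate is a poor leaving group in the enolate steps and can be exchanged directly for acetate in step 8.

Step 3
Reactants: 4 2,2,6-trimethyl-4H-1,3-dioxin-4-one; 5 acetyl chloride
Product: 7 2,2-dimethyl-6-(2-oxopropyl)-4H-1,3-dioxin-4-one, via lithium dienolate 6 (not isolated)
Conditions: 4 (2 equiv), LDA (2 equiv), THF, −78 °C; AcCl (1 equiv), −78 °C; 1 M HCl
Reagents that add atoms: none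
Why: γ-Selective C-acylation (vinylogous Claisen condensation) of the cross-conjugated lithium dienolate 6 with an acid chloride is a standard entry to 6-(2-oxoalkyl)dioxinones, and the extra equivalent of 6 takes up the acidic proton of 7 so that acylation can run to completion.

Step 4
Reactants: 7 2,2-dimethyl-6-(2-oxopropyl)-4H-1,3-dioxin-4-one; 3 (3R)-3-(tert-butyldimethylsilyloxy)-N-methoxy-N-methyltetradecanamide
Product: 9 6-[(6R)-6-(tert-butyldimethylsilyloxy)-2,4-dioxoheptadecyl]-2,2-dimethyl-4H-1,3-dioxin-4-one, via dilithio dianion 8 (not isolated)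
Conditions: 7 (2 equiv), LDA (4.2 equiv), THF, −78 °C; 3 (1 equiv), −78 → −20 °C; 1 M HCl, 0 °C
Reagents that add atoms: none
Why: In this acetoacetate-type dianion acylation (crossed Claisen condensation in the Weinreb ketone synthesis manner) the terminal, more basic carbon of 8 attacks the amide, whose chelated addition stage holds until the acidic quench, so over-addition, quenching of the dianion by an acidic product and E1cB loss of the silyloxy group should all be suppressed while the stereocentre stays a spectator.

Step 5
Reactants: 9 6-[(6R)-6-(tert-butyldimethylsilyloxy)-2,4-dioxoheptadecyl]-2,2-dimethyl-4H-1,3-dioxin-4-one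
Product: 11 5-[(2R)-2-(tert-butyldimethylsilyloxy)tridecyl]-7-hydroxy-2,2-dimethyl-4H-1,3-benzodioxin-4-one, via cyclic aldol 10 (not isolated)
Conditions: Et3N (excess), CH2Cl2, rt; dilute aq. HCl wash
Reagents that add atoms: none
Why: Et3N reversibly deprotonates the doubly activated methylenes C1′ and C3′ of 9 to an extended enolate whose electron density reaches the dioxinone α-carbon C5 (future arene C1); this carbon adds to the C4′ ketone (future C6) to give carbinol 10, which should lose water by E1cB, and enolization of the C2′ ketone to the C4 phenol then makes the sequence irreversible. The closest known reaction type is the base-mediated biomimetic aldol aromatization of 3,5,7-triketo esters and of their dioxinone-masked forms to resorcylates. The single ring closed, the carbocycle, forms in a 6-(enolendo)-exo-trig mode, since the dioxinone C5=C6 π bond that delivers the electrons lies inside the new ring while the ketone C=O is exocyclic to it. No stereocentre made here survives (the carbinol carbon of 10 becomes sp2), and the silyloxy-bearing centre, separated from the ketone by a CH2 that the amine cannot deprotonate, should keep its R configuration. The step needs C-aldol closure in preference to O-cyclization, to Claisen closure on the carboxyl carbon and to β-elimination of silanolate. The substrate secures this because the carboxyl is locked in the cyclic acylal and is not released as an acylketene at room temperature, because only the α-carbon reaches the distal ketone through a six-membered array, and because the bulky silanolate is a poor leaving group beside a non-enolized CH2.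

Step 6
Reactants: 11 5-[(2R)-2-(tert-butyldimethylsilyloxy)tridecyl]-7-hydroxy-2,2-dimethyl-4H-1,3-benzodioxin-4-one
Product: 12 5-[(2R)-2-(tert-butyldimethylsilyloxy)tridecyl]-7-methoxy-2,2-dimethyl-4H-1,3-benzodioxin-4-one
Conditions: MeI, K2CO3, acetone, rt → 40 °C
Reagents that add atoms: iodomethane, CI
Why: Williamson O-methylation needs no regiocontrol, because the C7 phenol of the benzodioxinone is the only acidic OH while the other phenol and the carboxyl are held in the acetonide.

Step 7
Reactants: 12 5-[(2R)-2-(tert-butyldimethylsilyloxy)tridecyl]-7-methoxy-2,2-dimethyl-4H-1,3-benzodioxin-4-one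
Product: 14 benzyl 2-(benzyloxy)-6-[(2R)-2-(tert-butyldimethylsilyloxy)tridecyl]-4-methoxybenzoate, via sodium phenolate 13 (not isolated)
Conditions: BnOH, NaH, THF, 0 °C → rt; then BnBr, n-Bu4NI (cat.), DMF, rt → 40 °C
Reagents that add atoms: benzyl alcohol, OCc1ccccc1; benzyl bromide, BrCc1ccccc1
Why: Alkoxide transesterification of the benzodioxinone (addition–elimination at the ring carbonyl followed by loss of acetone) should unveil phenolate 13, which is trapped in the same flask by Williamson benzylation, and the secondary silyl ether is inert to alkoxide.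

Step 8
Reactants: 14 benzyl 2-(benzyloxy)-6-[(2R)-2-(tert-butyldimethylsilyloxy)tridecyl]-4-methoxybenzoate
Product: 15 benzyl 6-[(2R)-2-acetoxytridecyl]-2-(benzyloxy)-4-methoxybenzoate
Conditions: Ac2O (excess), Cu(OTf)2 (5 mol %), CH2Cl2, 0 °C → rt
Reagents that add atoms: acetic anhydride, CC(=O)OC(C)=O
Why: In this Lewis-acid-catalysed direct exchange of a tert-butyldimethylsilyl ether for an acetate, acylation on oxygen and Si–O cleavage leave the C–O bond and hence the R configuration untouched, and because no free hydroxyl or alkoxide is released, lactonization onto the neighbouring benzyl ester has no opportunity.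

Step 9
Reactants: 15 benzyl 6-[(2R)-2-acetoxytridecyl]-2-(benzyloxy)-4-methoxybenzoate
Product: 16 2-[(2R)-2-acetoxytridecyl]-6-hydroxy-4-methoxybenzoic acid
Conditions: H2 (1 atm), 10% Pd/C, EtOAc, rt
Reagents that add atoms: none
Why: Catalytic hydrogenolysis cleaves the benzyl ester and the aryl benzyl ether together under neutral conditions that leave the homobenzylic acetate, the methyl ether, the arene and the stereocentre alone.

Compound list
1 | (R)-3-hydroxytetradecanoic acid | CCCCCCCCCCC[C@@H](O)CC(=O)O | starting material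
2 | (3R)-3-hydroxy-N-methoxy-N-methyltetradecanamide | CCCCCCCCCCC[C@@H](O)CC(=O)N(C)OC | intermediate
3 | (3R)-3-(tert-butyldimethylsilyloxy)-N-methoxy-N-methyltetradecanamide | CCCCCCCCCCC[C@H](CC(=O)N(C)OC)O[Si](C)(C)C(C)(C)C | intermediate
4 | 2,2,6-trimethyl-4H-1,3-dioxin-4-one | CC1=CC(=O)OC(C)(C)O1 | starting material
5 | acetyl chloride | CC(=O)Cl | starting material
6 | lithium 2,2-dimethyl-6-methylidene-1,3-dioxin-4-olate (lithium dienolate of 4) | [Li+].C=C1C=C([O-])OC(C)(C)O1 | intermediate
7 | 2,2-dimethyl-6-(2-oxopropyl)-4H-1,3-dioxin-4-one | CC(=O)CC1=CC(=O)OC(C)(C)O1 | intermediate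
8 | dilithio dianion of 7 | [Li+].[Li+].C=C([O-])C=C1C=C([O-])OC(C)(C)O1 | intermediate
9 | 6-[(6R)-6-(tert-butyldimethylsilyloxy)-2,4-dioxoheptadecyl]-2,2-dimethyl-4H-1,3-dioxin-4-one | CCCCCCCCCCC[C@H](CC(=O)CC(=O)CC1=CC(=O)OC(C)(C)O1)O[Si](C)(C)C(C)(C)C | intermediate
10 | 5-[(2R)-2-(tert-butyldimethylsilyloxy)tridecyl]-5-hydroxy-2,2-dimethyl-5,6-dihydro-4H-1,3-benzodioxine-4,7(8H)-dione (carbinol epimers) | CCCCCCCCCCC[C@H](CC1(O)CC(=O)CC2=C1C(=O)OC(C)(C)O2)O[Si](C)(C)C(C)(C)C | intermediate
11 | 5-[(2R)-2-(tert-butyldimethylsilyloxy)tridecyl]-7-hydroxy-2,2-dimethyl-4H-1,3-benzodioxin-4-one | CCCCCCCCCCC[C@H](Cc1cc(O)cc2OC(C)(C)OC(=O)c12)O[Si](C)(C)C(C)(C)C | intermediate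
12 | 5-[(2R)-2-(tert-butyldimethylsilyloxy)tridecyl]-7-methoxy-2,2-dimethyl-4H-1,3-benzodioxin-4-one | CCCCCCCCCCC[C@H](Cc1cc(OC)cc2OC(C)(C)OC(=O)c12)O[Si](C)(C)C(C)(C)C | intermediate
13 | sodium 2-(benzyloxycarbonyl)-3-[(2R)-2-(tert-butyldimethylsilyloxy)tridecyl]-5-methoxyphenolate | [Na+].CCCCCCCCCCC[C@H](Cc1cc(OC)cc([O-])c1C(=O)OCc2ccccc2)O[Si](C)(C)C(C)(C)C | intermediate
14 | benzyl 2-(benzyloxy)-6-[(2R)-2-(tert-butyldimethylsilyloxy)tridecyl]-4-methoxybenzoate | CCCCCCCCCCC[C@H](Cc1cc(OC)cc(OCc2ccccc2)c1C(=O)OCc3ccccc3)O[Si](C)(C)C(C)(C)C | intermediate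
15 | benzyl 6-[(2R)-2-acetoxytridecyl]-2-(benzyloxy)-4-methoxybenzoate | CCCCCCCCCCC[C@H](Cc1cc(OC)cc(OCc2ccccc2)c1C(=O)OCc3ccccc3)OC(C)=O | intermediate
16 | 2-[(2R)-2-acetoxytridecyl]-6-hydroxy-4-methoxybenzoic acid | CCCCCCCCCCC[C@H](Cc1cc(OC)cc(O)c1C(=O)O)OC(C)=O | target

Total step count: 9. Longest linear sequence: 8 steps (steps 1, 2 and 4–9, from 1). Step 3 is a one-step side branch from 4 and 5.

Steps most likely to fail

Step 5 (key step). The enolized chain may cyclize through oxygen, stall before dehydration, or degrade on long exposure to base. The fallback sets out from 9 and returns at 14, and it removes the mask before the ring is made.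
- Heating 9 with BnOH in toluene at 110 °C should extrude acetone by retro-[4+2] to the acylketene (9R)-9-(tert-butyldimethylsilyloxy)-3,5,7-trioxoicos-1-en-1-one F1.
- This is trapped at once as benzyl (9R)-9-(tert-butyldimethylsilyloxy)-3,5,7-trioxoicosanoate F2.
- Cs2CO3 in CH2Cl2/i-PrOH followed by AcOH should aromatize the open-chain triketo ester to benzyl 6-[(2R)-2-(tert-butyldimethylsilyloxy)tridecyl]-2,4-dihydroxybenzoate F3.
- MeI (1 equiv) with K2CO3 in acetone should methylate only the non-chelated C4 phenol, giving benzyl 6-[(2R)-2-(tert-butyldimethylsilyloxy)tridecyl]-2-hydroxy-4-methoxybenzoate F4.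
- BnBr with K2CO3 in DMF then gives 14.

Step 4. Proton transfer may win over C–C bond formation, addition to the weakly electrophilic amide may be sluggish, and the dianion may self-condense on warming. The fallback sets out from 3 and returns at 9, and it replaces acylation by aldol addition and oxidation.
- DIBAL-H in CH2Cl2 at −78 °C should reduce 3 to (3R)-3-(tert-butyldimethylsilyloxy)tetradecanal F5.
- Dianion 8 should add to the aldehyde at −78 °C through its terminal carbon, giving 6-[(6R)-6-(tert-butyldimethylsilyloxy)-4-hydroxy-2-oxoheptadecyl]-2,2-dimethyl-4H-1,3-dioxin-4-one F6. The mixture of carbinol epimers is of no consequence.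
- Dess–Martin periodinane (slight excess only) in CH2Cl2 should oxidize the carbinol to 9.

Step 8. Exchange at the hindered secondary silyl ether may be slow. Lewis-acid-induced loss of the aryl benzyl ether or C-acetylation of the electron-rich ring could then take over. The fallback sets out from 14 and returns at 15, and it separates deprotection from acylation.
- HF·pyridine buffered with extra pyridine in THF at 0 °C should give benzyl 2-(benzyloxy)-6-[(2R)-2-hydroxytridecyl]-4-methoxybenzoate F7 without ever forming an alkoxide.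
- The crude alcohol is kept cold and is not chromatographed, to limit lactonization.
- It is acetylated at once with Ac2O, DMAP and pyridine in CH2Cl2 at 0 °C to give 15.

Further compounds
F1 | step 5 | (9R)-9-(tert-butyldimethylsilyloxy)-3,5,7-trioxoicos-1-en-1-one (acylketene) | CCCCCCCCCCC[C@H](CC(=O)CC(=O)CC(=O)C=C=O)O[Si](C)(C)C(C)(C)C
F2 | step 5 | benzyl (9R)-9-(tert-butyldimethylsilyloxy)-3,5,7-trioxoicosanoate | CCCCCCCCCCC[C@H](CC(=O)CC(=O)CC(=O)CC(=O)OCc1ccccc1)O[Si](C)(C)C(C)(C)C
F3 | step 5 | benzyl 6-[(2R)-2-(tert-butyldimethylsilyloxy)tridecyl]-2,4-dihydroxybenzoate | CCCCCCCCCCC[C@H](Cc1cc(O)cc(O)c1C(=O)OCc2ccccc2)O[Si](C)(C)C(C)(C)C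
F4 | step 5 | benzyl 6-[(2R)-2-(tert-butyldimethylsilyloxy)tridecyl]-2-hydroxy-4-methoxybenzoate | CCCCCCCCCCC[C@H](Cc1cc(OC)cc(O)c1C(=O)OCc2ccccc2)O[Si](C)(C)C(C)(C)C
F5 | step 4 | (3R)-3-(tert-butyldimethylsilyloxy)tetradecanal | CCCCCCCCCCC[C@H](CC=O)O[Si](C)(C)C(C)(C)C
F6 | step 4 | 6-[(6R)-6-(tert-butyldimethylsilyloxy)-4-hydroxy-2-oxoheptadecyl]-2,2-dimethyl-4H-1,3-dioxin-4-one (carbinol epimers) | CCCCCCCCCCC[C@H](CC(O)CC(=O)CC1=CC(=O)OC(C)(C)O1)O[Si](C)(C)C(C)(C)C
F7 | step 8 | benzyl 2-(benzyloxy)-6-[(2R)-2-hydroxytridecyl]-4-methoxybenzoate | CCCCCCCCCCC[C@H](Cc1cc(OC)cc(OCc2ccccc2)c1C(=O)OCc3ccccc3)O
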